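Its constants are invented; the run is a simulation.

Find the one concentration that sets the pace in these flasks before you reckon any yield.

common to all: L 0.25 mM
- west: Z 0.050 M; a single well-mixed tank run continuously and read at steady state, 5.0 h in it on average
- south: Z 0.050 M; everything together in a closed stirred flask, run for 5.0 h; time 5.0 h
- south-east: Z 0.050 M (fed, over 5.00 h); a stirred flask in which Z is dosed at a steady rate over 5.00 h without added volume, worked up at 5.0 h; time 5.0 h

    Z + Q ⇌ X + Q, rate k1*[Z]*[Q] forward; the back reaction follows from the equilibrium constant (K1 = 1.5, k1 = 14900 M⁻¹ h⁻¹)
    L → Q (k2 = 0.257 h⁻¹)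
    X ⇌ D (K3 = 2.15, k3 = 0.546 h⁻¹)
    G + Q ⇌ E + Q, rate k4*[Q]*[G] forward; the back reaction follows from the equilibrium constant (K4 = 13.6, k4 = 13800 M⁻¹ h⁻¹)
    X + Q ⇌ G + Q, rate k5*[Q]*[X] forward; the back reaction follows from the equilibrium constant (K5 = 1.94, k5 = 268 M⁻¹ h⁻¹)

* the set-up with the highest amount of X at the outlet or at the end, in percent of the Z put in ("none" if the first two lie within 2 percentage points) (west / south / south-east / none)
* amount of X at the outlet or at the end, in percent of the Z put in, west
* amount of X at the outlet or at the end, in percent of the Z put in, south
* amount of X at the outlet or at the end, in percent of the Z put in, south-east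

- the stated concentrations are those of everything mixed, before any reaction; amounts are the same in each set-up
- the feed brings no volume worth counting
- run time (south): 5.0 h

That concentration is c(Q): at a given c(Q) the steps between Z and X are first order, with k·c(Q) as a pseudo-first-order constant, and Q grows from L on its own clock, whether or not Z is dosed.

Now turn the question round. Two things could put south ahead of south-east: X keeping over the run, or the dosed Z lagging far behind its feed at the end. X does not keep in south-east, since X and D relax with a half-life of 0.866 h, shorter than the 5.0 h of the run. So test the lag, with Q as it stands at the end: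

c(Q) = 0.25 mM · (1 − exp(−0.257 h⁻¹ · 5.0 h)) = 0.181 mM

κ(Z) = 14900 M⁻¹ h⁻¹ · c(Q) · (1 + 1/1.5) = 4.49 h⁻¹

κ(D) = 0.546 h⁻¹ · (1 + 1/2.15) = 0.800 h⁻¹

ρ = κ(Z)/κ(D) = 5.61

Call ρ the pace ratio, the rate at which Z and X find their balance over the rate at which X and D find theirs. It stands well above one, so by this estimate Z dosed late into south-east reaches its balance with X faster than X reaches its balance with D, and I expect south-east ahead of south. This reckoning gives an order and no percentages.

The forecast names south-east, with 30.5% for west, 27% for south and 34% for south-east, on the ground that “dosing does best because fresh Z keeps feeding X right up to the end”.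

The simulation gives south-east, with 30.5% for west, 28.1% for south and 34.5% for south-east.

The drain to D is part of the reason: with X to D struck out both ways, south rises from 28.1% to 55.1% and south-east from 34.5% to 54.2%, and the order turns. Now take a neighbour of south-east charged with L at 1.0 × 10⁻⁴ M, all else held: c(Q) falls in proportion, so ρ becomes 2.25, still above one, and X should barely move while more Z stays unconverted. That flask ends with 32.8% of X and 38% of Z, against 34.5% and 29.4% in south-east.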